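Amounts first: each substrate hand is half of the substrate charged, so read each hand as a fraction of its own charge.

common to all: left-handed substrate 0.15 M; right-handed substrate 0.15 M
- maple: partner 0.23 M; protic impurity 0.015 M; run made earlier
- flask: partner 0.450 M; protic impurity 0.0150 M; time 3.0 min

maple run (percent of the left-handed substrate and right-handed substrate together charged)

| time / s | right-handed substrate / % | left-handed substrate / % | left-handed product / % |
|---|---|---|---|
| 10.0 | 48.7 | 42.9 | 6.8 |
| 12.0 | 48.4 | 40.8 | 9.7 |
| 20.0 | 47.1 | 38.3 | 12.8 |

(standard deviation of a reading: 0.5 percentage points)

- partner is single-handed; left-handed substrate and right-handed substrate are mirror images of each other, charged as a racemate, each of them at the stated concentration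
- the analysis behind the earlier runs scatters by 0.5 percentage points, standard deviation
- the handed part of partner does not stay in what it makes, so the products of the two hands are mirror images too

1. whether the excess of right-handed substrate over left-handed substrate among what is left of the two reaches 80% by 3.0 min (yes / no)
2. the highest excess of right-handed substrate over left-handed substrate among what is left of the two up to 3.0 min

1. In the maple run, take the logarithm of each hand's fraction. Sum these over the readings, then divide the left-handed sum by the right-handed sum. The quotient is 5.25.
2. Call it the selectivity factor: how many times faster left-handed substrate goes than right-handed substrate at the same partner. Both hands meet one partner, so partner cancels. It is a reading and carries the scatter.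
3. Turn the wanted 80% into a ratio of right-handed to left-handed substrate: 9.00. My estimate from the factor puts the flask there at 59.7% of the right-handed charge and 6.63% of the left-handed charge.
4. Test whether one number is enough, since it tells how far, not how soon. Count the impurity in: my estimate for the flask uses 47.9% of its partner charge, less than the charge.
5. Scale the maple pace at 20.0 s to the flask's mean free partner. This gives 2.18 min, sooner than 3.0 min. So my reckoning says yes.

The forecast differs: no, with a top of 45%, holding that “the excess must peak and then decay”.

The flask answers yes, and its highest excess up to 3.0 min is 90.4%.

partner + left-handed substrate → left-handed product (k = 0.0770 /M/s); partner + right-handed substrate → right-handed product (k = 0.0120 /M/s); left-handed product ⇌ right-handed product (k = 0.00200 /s); partner → decomposed reagent (k = 9.20 × 10⁻⁴ /s); partner + protic impurity → quenched reagent (k = 0.330 /M/s) It reaches 80% at 1.98 min, when right-handed substrate stands at 33.3% of both substrates charged. Use the factor once more. In the flask at 3.00 min, 58% of the right-handed charge is still there. Raise that fraction to the power 5.25, and it gives 5.51% of the left-handed charge. The flask holds 2.9%.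

The readings are simulated with constants of no real substance; noise was put on by code.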